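## Retrosynthetic overview

1. The target is cut at its two C‑15 O–acyl bonds into three copies of one monomer **24**: a 15‑hydroxydrim‑8(12)‑ene whose C‑11 oxygen is the ether oxygen of a (2R,3S)‑isocitrate with three different esters.
2. Rings A and B of **24** form together, from the acyclic epoxy‑diene‑allylsilane **23**: the (R)‑2,2‑disubstituted epoxide starts the cyclisation, the (Z)‑allylsilane ends it as the exocyclic methylene.
3. The hindered C‑11 ether is made before any ring exists, as a simple allylic ether (**7** + **20**); CH2SiMe3 (Negishi) and the epoxide (asymmetric Corey–Chaykovsky) are put in afterwards.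
4. Isocitrate **7** comes from D‑malic acid by Fráter–Seebach alkylation; bromide **20** from a chloro ketal, acetylene, AlMe3, oxirane and propargyl alcohol.
5. Ring order: rings A and B of each unit close in step 13 on the monomer; no other step forms a ring, and the three bicyclic units are then joined by two esterifications.

Conventions: drimane numbering (C‑11 = OCH2 on C‑9; C‑12 = exocyclic CH2 on C‑8; C‑15 = CH2O on C‑4, α, equatorial). Isocitrate carboxyls: a on the ether carbon C‑1', b central on C‑2', c the CH2CO2 arm. Units: X (free 15‑OH), Y (middle), Z (free carboxyl b).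

Assumption: the LaLi3(binaphthoxide)3 catalyst made from (R)‑BINOL is taken to be the antipode that transfers CH2 to the Si face of ketone **22** (R epoxide); if the first run shows the opposite sense, the (S)‑BINOL catalyst is used unchanged otherwise.

## Route

Step 1
Reactants: 1 D‑malic acid
Product: 3 (R)-malic acid 1-methyl ester, via trifluoroacetoxysuccinic anhydride 2 (not isolated)
Conditions: (CF3CO)2O, 0 °C to rt; evaporate; MeOH, rt
Reagents that add atoms: methanol, CO
Why: Anhydride alcoholysis, in which methanol opens the O‑acylated anhydride at the carbonyl next to the acyloxy carbon and then removes the trifluoroacetate, so only carboxyl a is esterified and the D‑malic stereocentre is untouched.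

Step 2
Reactants: 3 (R)-malic acid 1-methyl ester
Product: 4 1-methyl 4-[2-(trimethylsilyl)ethyl] (R)-malate
Conditions: DCC, DMAP (cat.), Me3SiCH2CH2OH (3 equiv), CH2Cl2, 0 °C to rt
Reagents that add atoms: 2-(trimethylsilyl)ethanol, C[Si](C)(C)CCO
Why: Steglich esterification of the free carboxyl with an excess of a primary alcohol, which outruns the hindered secondary hydroxyl of 3; no stereocentre is involved.

Step 3
Reactants: 4 1-methyl 4-[2-(trimethylsilyl)ethyl] (R)-malate; 5 tert-butyl bromoacetate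
Product: 7 isocitrate alcohol (a = Me; b = CH2CH2SiMe3; c = tBu; 1'R,2'S), via dilithium alkoxide-enolate 6 (not isolated)
Conditions: LiN(SiMe3)2 (2.2 equiv), THF, −78 to −20 °C; then 5, −78 to −10 °C
Reagents that add atoms: none
Why: Fráter–Seebach alkylation, in which the chelated lithium alkoxide‑enolate is alkylated anti to the alkoxide and so sets C‑2' as S (about 9:1, minor isomer removed by chromatography).

Step 4
Reactants: 8 2-(3-chloropropyl)-2-methyl-1,3-dioxolane
Product: 9 2-methyl-2-(pent-4-yn-1-yl)-1,3-dioxolane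
Conditions: LiC≡CH·H2NCH2CH2NH2, DMSO, rt
Reagents that add atoms: lithium acetylide ethylenediamine complex, [Li]C#C.NCCN
Why: SN2 alkylation of an acetylide by a primary chloride in a dipolar aprotic solvent.

Step 5
Reactants: 9 2-methyl-2-(pent-4-yn-1-yl)-1,3-dioxolane
Product: 12 (E)-4-methyl-7-(2-methyl-1,3-dioxolan-2-yl)hept-3-en-1-ol, via alkenylalane 10 (not isolated), via lithium alkenylalanate 11 (not isolated)
Conditions: Me3Al (2.5 equiv), Cp2ZrCl2 (0.2 equiv), H2O (1 equiv), CH2Cl2, −20 °C; n‑BuLi, −78 °C; oxirane, THF, −78 °C to rt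
Reagents that add atoms: trimethylaluminium, C[Al](C)C; oxirane, C1CO1
Why: Negishi zirconium‑catalysed carboalumination adds Me and Al syn (Me to the inner carbon), and the derived alanate opens oxirane with retention, fixing the E trisubstituted C‑5=C‑10 alkene; the low temperature spares the ketal.

Step 6
Reactants: 12 (E)-4-methyl-7-(2-methyl-1,3-dioxolan-2-yl)hept-3-en-1-ol
Product: 13 2-[(E)-7-iodo-4-methylhept-4-en-1-yl]-2-methyl-1,3-dioxolane
Conditions: I2, PPh3, imidazole, CH2Cl2, 0 °C
Reagents that add atoms: iodine, II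
Why: Appel‑type iodination of a primary alcohol under imidazole buffering, which keeps the ketal and the alkene geometry.

Step 7
Reactants: 13 2-[(E)-7-iodo-4-methylhept-4-en-1-yl]-2-methyl-1,3-dioxolane; 14 propargyl alcohol
Product: 16 (E)-7-methyl-10-(2-methyl-1,3-dioxolan-2-yl)dec-6-en-2-yn-1-ol, via dilithiated propargyl alcohol 15 (not isolated)
Conditions: 14, n‑BuLi (2.05 equiv), THF–DMPU, −78 to 0 °C; then 13, 0 °C to rt
Reagents that add atoms: none
Why: C‑alkylation of the O,C‑dilithio derivative of propargyl alcohol by a primary iodide (acetylide SN2), which brings in C‑8, C‑9 and C‑11 at once.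

Step 8
Reactants: 16 (E)-7-methyl-10-(2-methyl-1,3-dioxolan-2-yl)dec-6-en-2-yn-1-ol
Product: 19 (6E,10Z)-12-hydroxy-10-iodo-6-methyldodeca-6,10-dien-2-one, via cyclic vinylalanate 17 (not isolated), via iodo ketal alcohol 18 (not isolated)
Conditions: NaAlH2(OCH2CH2OMe)2, THF, 0 °C to rt; EtOAc; I2, −78 °C; then 2 M HCl, THF, rt
Reagents that add atoms: iodine, II; water, O
Why: Alkoxide‑directed trans‑hydroalumination of the propargylic alcohol and iodinolysis with retention give the (Z)-3-iodoallylic alcohol, and the acid work‑up hydrolyses the dioxolane to the methyl ketone.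

Step 9
Reactants: 19 (6E,10Z)-12-hydroxy-10-iodo-6-methyldodeca-6,10-dien-2-one
Product: 20 (6E,10Z)-12-bromo-10-iodo-6-methyldodeca-6,10-dien-2-one
Conditions: CBr4, PPh3, CH2Cl2, 0 °C
Reagents that add atoms: tetrabromomethane, BrC(Br)(Br)Br
Why: Appel bromination of the primary allylic alcohol under neutral conditions without allylic transposition.

Step 10
Reactants: 20 (6E,10Z)-12-bromo-10-iodo-6-methyldodeca-6,10-dien-2-one; 7 isocitrate alcohol (1.5 equiv)
Product: 21 iodo‑dienyl ketone ether of 7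
Conditions: Ag2O, 4 Å molecular sieves, CH2Cl2, dark, rt
Reagents that add atoms: none
Why: Silver oxide‑mediated Williamson etherification of the α‑hydroxy ester under non‑basic conditions, so C‑1' and C‑2' neither epimerise nor eliminate, while the electron‑poor iodoalkene keeps the allylic bromide from ionising and the Z geometry is kept.

Step 11
Reactants: 21 iodo‑dienyl ketone ether of 7
Product: 22 (Z)-allylsilane ketone ether
Conditions: Me3SiCH2ZnCl (from Me3SiCH2MgCl and ZnCl2, 2 equiv), Pd(PPh3)4 (5 mol%), THF, rt to 40 °C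
Reagents that add atoms: (trimethylsilyl)methylzinc chloride, C[Si](C)(C)C[Zn]Cl
Why: Negishi sp2–sp3 coupling under zerovalent palladium catalysis proceeds with retention of alkene geometry and tolerates the ketone and the three esters, giving the (Z)-allylsilane that will end the cyclisation.

Step 12
Reactants: 22 (Z)-allylsilane ketone ether
Product: 23 (R)-epoxy‑diene‑allylsilane ether
Conditions: Me2S(O)=CH2 (1.2 equiv, from Me3S(O)I and NaH), LaLi3[(R)-binaphthoxide]3 (5 mol%), (2,4,6-(MeO)3C6H2)3P=O (5 mol%), 5 Å molecular sieves, THF, rt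
Reagents that add atoms: dimethylsulfoxonium methylide, C[S+](C)(=O)[CH2-]
Why: Catalytic asymmetric Corey–Chaykovsky epoxidation of a methyl ketone, in which the lanthanum–lithium binaphthoxide/phosphine oxide catalyst directs CH2 to the Si face and sets the (R)-2,2-disubstituted epoxide (about 90–95% ee expected; the minor epimer is a diastereomer because of the isocitrate and is removed after step 13).

Step 13
Reactants: 23 (R)-epoxy‑diene‑allylsilane ether
Product: 24 monomer (15‑hydroxydrim‑8(12)‑en‑11‑yl ether of 7)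
Conditions: MeAlCl2 (4 equiv), CH2Cl2, −78 °C; Et3N–MeOH quench; aq. potassium sodium tartrate
Reagents that add atoms: none
Why: Proposed new method: MeAlCl2 binds the epoxide oxygen and the C‑5=C‑10 π bond attacks the tertiary epoxide carbon from the back (SN2‑like, inversion at C‑4) through a chair with the aluminate‑bearing CH2O arm equatorial, the C‑10 cation is caught in a second chair by the (Z)-allylsilane (C‑11 equatorial, 9β) and the β‑silyl cation loses Me3Si to leave the 8(12)-methylene, so the one epoxide stereocentre fixes C‑4, C‑5, C‑10 and C‑9 while rings A and B close together; the closest known reaction type is the Lewis acid‑promoted cationic cyclisation of trisubstituted epoxy‑polyenes ended by allylsilanes, from which this differs in the terminal 2,2‑disubstituted epoxide that leaves the primary C‑15 alcohol and no C‑3 oxygen.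

Step 14
Reactants: 24 monomer
Product: 26 monomer with free carboxyl c, via bis(trimethylsilyl) derivative 25 (not isolated)
Conditions: Me3SiOTf (3 equiv), 2,6‑lutidine (4 equiv), CH2Cl2, 0 °C to rt; then aq. citric acid, MeOH
Reagents that add atoms: none
Why: Silyl triflate‑mediated tert‑butyl ester cleavage (loss of isobutene to the silyl ester) under buffered, non‑protic conditions that leave the exocyclic alkene, the silylethyl ester and the methyl ester alone; no stereocentre is touched.

Step 15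
Reactants: 26 monomer with free carboxyl c
Product: 27 monomer Z (a = Me; b = CH2CH2SiMe3; c = Me; 15‑OH free)
Conditions: Me3SiCHN2, toluene–MeOH, 0 °C
Reagents that add atoms: (trimethylsilyl)diazomethane, C[Si](C)(C)C=[N+]=[N-]
Why: O‑Methylation of a carboxylic acid by a diazoalkane, neutral and without risk to C‑1' or C‑2'.

Step 16
Reactants: 24 monomer
Product: 28 15‑O‑tert‑butoxycarbonyl monomer
Conditions: Boc2O (2 equiv), DMAP (0.3 equiv), CH2Cl2, rt
Reagents that add atoms: di-tert-butyl dicarbonate, CC(C)(C)OC(=O)OC(=O)OC(C)(C)C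
Why: DMAP‑catalysed carbonate formation on the neopentyl primary alcohol, giving a group that survives fluoride and leaves together with the tert‑butyl esters at the end.

Step 17
Reactants: 28 15‑O‑tert‑butoxycarbonyl monomer
Product: 29 acid X (carboxyl b free)
Conditions: Bu4NF, THF, 0 °C; aq. KHSO4
Reagents that add atoms: none
Why: Fluoride‑induced fragmentation of the 2‑(trimethylsilyl)ethyl ester, leaving the methyl ester, tert‑butyl ester and carbonate in place.

Step 18
Reactants: 29 acid X; 24 monomer (unit Y)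
Product: 30 dimer X–Y
Conditions: 2‑methyl‑6‑nitrobenzoic anhydride (1.3 equiv), DMAP, Et3N, CH2Cl2, rt
Reagents that add atoms: none
Why: Shiina mixed‑anhydride esterification (acyl transfer through the acylpyridinium) of the hindered acid with the only free hydroxyl present, O‑15 of unit Y, at room temperature to protect the enolisable C‑2'.

Step 19
Reactants: 30 dimer X–Y
Product: 31 dimer acid (carboxyl b of Y free)
Conditions: Bu4NF, THF, 0 °C; aq. KHSO4
Reagents that add atoms: none
Why: Fluoride‑induced fragmentation of the single 2‑(trimethylsilyl)ethyl ester; the hindered inter‑unit ester and the other esters are inert to fluoride.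

Step 20
Reactants: 31 dimer acid; 27 monomer Z
Product: 32 protected trimer
Conditions: 2‑methyl‑6‑nitrobenzoic anhydride (1.3 equiv), DMAP, Et3N, CH2Cl2, rt
Reagents that add atoms: none
Why: Second Shiina esterification, joining carboxyl b of unit Y to O‑15 of unit Z, whose own carboxyl b is still masked.

Step 21
Reactants: 32 protected trimer
Product: 33 trimer with carboxyl b of Z free
Conditions: Bu4NF, THF, 0 °C; aq. KHSO4
Reagents that add atoms: none
Why: Fluoride‑induced fragmentation of the last 2‑(trimethylsilyl)ethyl ester.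

Step 22
Reactants: 33 trimer with carboxyl b of Z free
Product: 35 target, via persilylated trimer 34 (not isolated)
Conditions: Me3SiOTf (8 equiv), 2,6‑lutidine (10 equiv), CH2Cl2, 0 °C to rt; then aq. citric acid, MeOH
Reagents that add atoms: none
Why: Silyl triflate‑mediated cleavage of the two tert‑butyl esters and the tert‑butyl carbonate (each by loss of isobutene, the silyl carbonate then losing CO2 on work‑up) under buffered conditions that spare the three exocyclic alkenes, four methyl esters and two inter‑unit esters.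

## Compound list

1 | D‑malic acid, (R)-2-hydroxybutanedioic acid | O[C@@H](C(=O)O)CC(=O)O | starting material
2 | (3R)-2,5-dioxooxolan-3-yl trifluoroacetate (formed in the flask) | O=C1C[C@@H](OC(=O)C(F)(F)F)C(=O)O1 | intermediate
3 | (3R)-3-hydroxy-4-methoxy-4-oxobutanoic acid | O[C@@H](C(=O)OC)CC(=O)O | intermediate
4 | 1-methyl 4-[2-(trimethylsilyl)ethyl] (R)-malate | O[C@@H](C(=O)OC)CC(=O)OCC[Si](C)(C)C | intermediate
5 | tert-butyl bromoacetate | BrCC(=O)OC(C)(C)C | starting material
6 | dilithium alkoxide‑enolate of 4 (formed in the flask) | [Li]O[C@@H](C(=O)OC)C=C(O[Li])OCC[Si](C)(C)C | intermediate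
7 | 3-tert-butyl 1-methyl 2-[2-(trimethylsilyl)ethyl] (1R,2S)-1-hydroxypropane-1,2,3-tricarboxylate | O[C@@H](C(=O)OC)[C@H](CC(=O)OC(C)(C)C)C(=O)OCC[Si](C)(C)C | intermediate
8 | 2-(3-chloropropyl)-2-methyl-1,3-dioxolane | CC1(CCCCl)OCCO1 | starting material
9 | 2-methyl-2-(pent-4-yn-1-yl)-1,3-dioxolane | CC1(CCCC#C)OCCO1 | intermediate
10 | dimethyl[(E)-2-methyl-5-(2-methyl-1,3-dioxolan-2-yl)pent-1-en-1-yl]alane (formed in the flask) | C[Al](C)/C=C(C)/CCCC1(C)OCCO1 | intermediate
11 | lithium butyl(dimethyl)[(E)-2-methyl-5-(2-methyl-1,3-dioxolan-2-yl)pent-1-en-1-yl]alanate (formed in the flask) | [Li+].CCCC[Al-](C)(C)/C=C(C)/CCCC1(C)OCCO1 | intermediate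
12 | (E)-4-methyl-7-(2-methyl-1,3-dioxolan-2-yl)hept-3-en-1-ol | OCC/C=C(C)/CCCC1(C)OCCO1 | intermediate
13 | 2-[(E)-7-iodo-4-methylhept-4-en-1-yl]-2-methyl-1,3-dioxolane | ICC/C=C(C)/CCCC1(C)OCCO1 | intermediate
14 | propargyl alcohol (prop-2-yn-1-ol) | OCC#C | starting material
15 | O,C‑dilithio prop-2-yn-1-ol (formed in the flask) | [Li]OCC#C[Li] | intermediate
16 | (E)-7-methyl-10-(2-methyl-1,3-dioxolan-2-yl)dec-6-en-2-yn-1-ol | OCC#CCC/C=C(C)/CCCC1(C)OCCO1 | intermediate
17 | sodium 2,2-bis(2-methoxyethoxy)-2,5-dihydro-1,2-oxaluminol-2-uide carrying the (E)-4-methyl-7-(2-methyl-1,3-dioxolan-2-yl)hept-3-enyl chain on C‑3 (formed in the flask) | [Na+].COCCO[Al-]1(OCCOC)OCC=C1CC/C=C(C)/CCCC2(C)OCCO2 | intermediate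
18 | (2Z,6E)-3-iodo-7-methyl-10-(2-methyl-1,3-dioxolan-2-yl)deca-2,6-dien-1-ol (formed in the flask) | OC/C=C(I)/CC/C=C(C)/CCCC1(C)OCCO1 | intermediate
19 | (6E,10Z)-12-hydroxy-10-iodo-6-methyldodeca-6,10-dien-2-one | CC(=O)CCC/C(C)=C/CC/C(I)=C/CO | intermediate
20 | (6E,10Z)-12-bromo-10-iodo-6-methyldodeca-6,10-dien-2-one | CC(=O)CCC/C(C)=C/CC/C(I)=C/CBr | intermediate
21 | 3-tert-butyl 1-methyl 2-[2-(trimethylsilyl)ethyl] (1R,2S)-1-{[(2Z,6E)-3-iodo-7-methyl-11-oxododeca-2,6-dien-1-yl]oxy}propane-1,2,3-tricarboxylate | CC(=O)CCC/C(C)=C/CC/C(I)=C/CO[C@@H](C(=O)OC)[C@H](CC(=O)OC(C)(C)C)C(=O)OCC[Si](C)(C)C | intermediate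
22 | same triester, 1-{[(2Z,6E)-7-methyl-11-oxo-3-[(trimethylsilyl)methyl]dodeca-2,6-dien-1-yl]oxy} | CC(=O)CCC/C(C)=C/CC/C(C[Si](C)(C)C)=C/CO[C@@H](C(=O)OC)[C@H](CC(=O)OC(C)(C)C)C(=O)OCC[Si](C)(C)C | intermediate
23 | same triester, 1-{[(2Z,6E)-7-methyl-10-[(2R)-2-methyloxiran-2-yl]-3-[(trimethylsilyl)methyl]deca-2,6-dien-1-yl]oxy} | C[C@@]1(CCC/C(C)=C/CC/C(C[Si](C)(C)C)=C/CO[C@@H](C(=O)OC)[C@H](CC(=O)OC(C)(C)C)C(=O)OCC[Si](C)(C)C)CO1 | intermediate
24 | monomer: same triester, 1-{[(1S,4aR,5R,8aS)-5-(hydroxymethyl)-5,8a-dimethyl-2-methylidenedecahydronaphthalen-1-yl]methoxy}; drimane 4R,5R,9S,10S, trans‑decalin, 15‑OH free | C=C1CC[C@H]2[C@](C)(CO)CCC[C@]2(C)[C@H]1CO[C@@H](C(=O)OC)[C@H](CC(=O)OC(C)(C)C)C(=O)OCC[Si](C)(C)C | intermediate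
25 | 24 with O‑15 as trimethylsilyl ether and carboxyl c as trimethylsilyl ester (formed in the flask) | C=C1CC[C@H]2[C@](C)(CO[Si](C)(C)C)CCC[C@]2(C)[C@H]1CO[C@@H](C(=O)OC)[C@H](CC(=O)O[Si](C)(C)C)C(=O)OCC[Si](C)(C)C | intermediate
26 | monomer with carboxyl c free (a = Me; b = CH2CH2SiMe3; 15‑OH free) | C=C1CC[C@H]2[C@](C)(CO)CCC[C@]2(C)[C@H]1CO[C@@H](C(=O)OC)[C@H](CC(=O)O)C(=O)OCC[Si](C)(C)C | intermediate
27 | monomer Z (a = Me; b = CH2CH2SiMe3; c = Me; 15‑OH free) | C=C1CC[C@H]2[C@](C)(CO)CCC[C@]2(C)[C@H]1CO[C@@H](C(=O)OC)[C@H](CC(=O)OC)C(=O)OCC[Si](C)(C)C | intermediate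
28 | 24 with O‑15 as tert‑butyl carbonate | C=C1CC[C@H]2[C@](C)(COC(=O)OC(C)(C)C)CCC[C@]2(C)[C@H]1CO[C@@H](C(=O)OC)[C@H](CC(=O)OC(C)(C)C)C(=O)OCC[Si](C)(C)C | intermediate
29 | acid X: 28 with carboxyl b free | C=C1CC[C@H]2[C@](C)(COC(=O)OC(C)(C)C)CCC[C@]2(C)[C@H]1CO[C@@H](C(=O)OC)[C@H](CC(=O)OC(C)(C)C)C(=O)O | intermediate
30 | dimer X–Y: carboxyl b of 29 esterified with O‑15 of 24 | C=C1CC[C@H]2[C@](C)(COC(=O)[C@@H](CC(=O)OC(C)(C)C)[C@@H](OC[C@H]3C(=C)CC[C@H]4[C@](C)(COC(=O)OC(C)(C)C)CCC[C@]34C)C(=O)OC)CCC[C@]2(C)[C@H]1CO[C@@H](C(=O)OC)[C@H](CC(=O)OC(C)(C)C)C(=O)OCC[Si](C)(C)C | intermediate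
31 | dimer acid: 30 with carboxyl b of unit Y free | C=C1CC[C@H]2[C@](C)(COC(=O)[C@@H](CC(=O)OC(C)(C)C)[C@@H](OC[C@H]3C(=C)CC[C@H]4[C@](C)(COC(=O)OC(C)(C)C)CCC[C@]34C)C(=O)OC)CCC[C@]2(C)[C@H]1CO[C@@H](C(=O)OC)[C@H](CC(=O)OC(C)(C)C)C(=O)O | intermediate
32 | protected trimer X–Y–Z: carboxyl b of unit Y of 31 esterified with O‑15 of 27 | C=C1CC[C@H]2[C@](C)(COC(=O)[C@@H](CC(=O)OC(C)(C)C)[C@@H](OC[C@H]3C(=C)CC[C@H]4[C@](C)(COC(=O)[C@@H](CC(=O)OC(C)(C)C)[C@@H](OC[C@H]5C(=C)CC[C@H]6[C@](C)(COC(=O)OC(C)(C)C)CCC[C@]56C)C(=O)OC)CCC[C@]34C)C(=O)OC)CCC[C@]2(C)[C@H]1CO[C@@H](C(=O)OC)[C@H](CC(=O)OC)C(=O)OCC[Si](C)(C)C | intermediate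
33 | trimer with carboxyl b of unit Z free; O‑15 of X still carbonate, carboxyls c of X and Y still tert‑butyl esters | C=C1CC[C@H]2[C@](C)(COC(=O)[C@@H](CC(=O)OC(C)(C)C)[C@@H](OC[C@H]3C(=C)CC[C@H]4[C@](C)(COC(=O)[C@@H](CC(=O)OC(C)(C)C)[C@@H](OC[C@H]5C(=C)CC[C@H]6[C@](C)(COC(=O)OC(C)(C)C)CCC[C@]56C)C(=O)OC)CCC[C@]34C)C(=O)OC)CCC[C@]2(C)[C@H]1CO[C@@H](C(=O)OC)[C@H](CC(=O)OC)C(=O)O | intermediate
34 | persilylated trimer: three trimethylsilyl esters and the trimethylsilyl carbonate on O‑15 of X (formed in the flask) | C=C1CC[C@H]2[C@](C)(COC(=O)[C@@H](CC(=O)O[Si](C)(C)C)[C@@H](OC[C@H]3C(=C)CC[C@H]4[C@](C)(COC(=O)[C@@H](CC(=O)O[Si](C)(C)C)[C@@H](OC[C@H]5C(=C)CC[C@H]6[C@](C)(COC(=O)O[Si](C)(C)C)CCC[C@]56C)C(=O)OC)CCC[C@]34C)C(=O)OC)CCC[C@]2(C)[C@H]1CO[C@@H](C(=O)OC)[C@H](CC(=O)OC)C(=O)O[Si](C)(C)C | intermediate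
35 | target | C=C1CC[C@H]2[C@](C)(COC(=O)[C@@H](CC(=O)O)[C@@H](OC[C@H]3C(=C)CC[C@H]4[C@](C)(COC(=O)[C@@H](CC(=O)O)[C@@H](OC[C@H]5C(=C)CC[C@H]6[C@](C)(CO)CCC[C@]56C)C(=O)OC)CCC[C@]34C)C(=O)OC)CCC[C@]2(C)[C@H]1CO[C@@H](C(=O)OC)[C@H](CC(=O)OC)C(=O)O | target

## Count and risk

Total step count: 22. Longest linear sequence: 17 (steps 4–13, then 16–22); steps 1–3 and 14–15 are side branches.

Most likely to fail:

**Step 13.** The terminal epoxide may rearrange to the aldehyde by hydride shift, the chair with axial CH2O may compete (giving the decalin of opposite sense), or the silyl allyl ether may eliminate to a diene. Fallback, a radical closure instead of a cationic one, setting out from 21 and coming back at 24: Negishi coupling of 21 with MeZnCl and Pd(PPh3)4 gives the methyl‑terminated ketone ether F1. The uncatalysed ylide Me2S(O)=CH2 then gives the epoxide F2 as both epimers at the oxirane carbon, which does not matter because the radical is planar. Cp2TiCl (from Cp2TiCl2 and Mn), 2,4,6‑collidine and Me3SiCl in THF at rt open the epoxide homolytically with trivalent titanium to the tertiary C‑4 radical; two 6‑endo closures follow, and the C‑8 alkyltitanium ends by β‑hydride loss to the exocyclic alkene. This gives 24 together with its diastereomer of opposite decalin sense, separable by chromatography because the isocitrate part is enantiopure.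

**Step 12.** The enantioselectivity on this long‑chain ketone, the sense of induction and the tolerance of the triester to the basic catalyst are all untested. Fallback, resolution instead of induction, setting out from 22 and coming back at 23: the uncatalysed ylide Me2S(O)=CH2 gives the 1:1 epimeric epoxide F3. Kinetic resolution with (salen)CrN3 (the antipode matched to the unwanted epimer) and Me3SiN3 opens the (S)-epoxide at its CH2 to the azido silyl ether F4 and leaves 23, which is separated by chromatography.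

**Step 18 (step 20 carries the same risk).** A hindered, enolisable β‑alkoxy acid must acylate a neopentyl alcohol; epimerisation at C‑2' or β‑elimination under DMAP and base is possible. Fallback, a preformed acyl donor activated by a thiophilic metal without base, setting out from 29 and coming back at 30: 29 with 2,2'-dipyridyl disulfide and PPh3 gives the S‑(pyridin-2-yl) thioester F5. AgOTf with 24 in toluene at rt then transfers the acyl group to O‑15 and gives 30.

Further compounds

F1 | step 13 | 3-tert-butyl 1-methyl 2-[2-(trimethylsilyl)ethyl] (1R,2S)-1-{[(2E,6E)-3,7-dimethyl-11-oxododeca-2,6-dien-1-yl]oxy}propane-1,2,3-tricarboxylate | CC(=O)CCC/C(C)=C/CC/C(C)=C/CO[C@@H](C(=O)OC)[C@H](CC(=O)OC(C)(C)C)C(=O)OCC[Si](C)(C)C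
F2 | step 13 | same triester, 1-{[(2E,6E)-3,7-dimethyl-10-(2-methyloxiran-2-yl)deca-2,6-dien-1-yl]oxy}, both epimers at the oxirane carbon | CC1(CCC/C(C)=C/CC/C(C)=C/CO[C@@H](C(=O)OC)[C@H](CC(=O)OC(C)(C)C)C(=O)OCC[Si](C)(C)C)CO1
F3 | step 12 | 23 as the 1:1 mixture of epimers at the oxirane carbon | CC1(CCC/C(C)=C/CC/C(C[Si](C)(C)C)=C/CO[C@@H](C(=O)OC)[C@H](CC(=O)OC(C)(C)C)C(=O)OCC[Si](C)(C)C)CO1
F4 | step 12 | same triester, 1-{[(2Z,6E,11S)-12-azido-7,11-dimethyl-3-[(trimethylsilyl)methyl]-11-(trimethylsilyloxy)dodeca-2,6-dien-1-yl]oxy} | C[C@](O[Si](C)(C)C)(CCC/C(C)=C/CC/C(C[Si](C)(C)C)=C/CO[C@@H](C(=O)OC)[C@H](CC(=O)OC(C)(C)C)C(=O)OCC[Si](C)(C)C)CN=[N+]=[N-]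
F5 | step 18 | S‑(pyridin-2-yl) thioester of acid 29 at carboxyl b | C=C1CC[C@H]2[C@](C)(COC(=O)OC(C)(C)C)CCC[C@]2(C)[C@H]1CO[C@@H](C(=O)OC)[C@H](CC(=O)OC(C)(C)C)C(=O)Sc1ccccn1
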